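## Analysis of the target

The target 35 is an eudesmane. Ring A (C1–C5, C10) and ring B (C5–C10) share the C5–C10 bond; C10 carries the angular methyl C14, C4 an exocyclic methylene (C15), and C7 a methyl acrylate unit (C11=C13, ester carbon C12). There are four stereocentres. C10 (methyl β) and C5 (hydroperoxide α) define a trans ring fusion; C3 carries the angelate on the β face, next to the exocyclic alkene; C7 holds the acrylate β (equatorial), remote from the other three across ring B. The tertiary allylic hydroperoxide does not survive phosphines, sulfides, hydrides, acylating agents or acid. The angelate isomerises easily to the tiglate, and the acrylate is a Michael acceptor open to conjugate reduction. The end of the synthesis is therefore fixed: ester before peroxide, peroxide last. The hard points are the quaternary C10 next to a fully substituted, oxygenated C5, the two oxygen functions at C3 and C5 flanking the C4 methylene, and the need to tell three alkenes and two esters apart. The strategy rests on one observation: C5 and C10 lie opposite each other in the ten-membered ring C1–C10 of a germacrane. That ring has two E-trisubstituted alkenes (C1=C10 and C4=C5) in a 1,5-relationship and a single stereocentre, C7. Closing C5–C10 across that ring gives both six-membered rings and a C4=C5 alkene to which C3, C5 and C15 are all allylic.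

## Retrosynthetic reasoning

**C5–O (35 to 34).** The hydroperoxide is taken off C5 and a hydrogen returned to C15, which restores the tetrasubstituted C4=C5 alkene of 34. It is the last group made because no later operation would tolerate it. The forward photo-oxygenation (Schenck ene reaction) must put oxygen on C5 from the α face and take its hydrogen from C15, not from C3 or C6.

**C3–O acyl bond (34 to 31 and 32).** The angelate is cut at the acyl–oxygen bond, giving alcohol 31 and angelic acid 32. Acylating just before the peroxide is made keeps the isomerisable Z-ester out of all earlier steps. It also turns the C3 oxygen into a group that does not steer the oxidant to the β face by hydrogen bonding. The forward step must acylate without Z to E isomerisation and with retention at C3.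

**C3 oxygen (31 to 30 to 29).** The carbinol goes back to enone 30, and the carbonyl is then removed to give 29. The C3 methylene of 29 is allylic to the tetrasubstituted alkene, so it can be oxidised after the ring system exists. The planar enone then lets a small hydride set the 3β configuration by axial attack. The forward oxidation must choose C3 over C6.

**C5–C10 (29 to 26), the key disconnection.** Cutting the ring-fusion bond and returning a proton to C5 opens both rings to the germacratriene ester 26. This is preferred to any cut inside one ring because a single bond removal takes away two rings and the quaternary centre, leaving C7 as the only stereocentre. The forward step must form C10 with the methyl β and leave the alkene at C4=C5.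

**C12 oxidation level (26 to 25, 24, 23, 22).** The acrylate is traced back to the silyl-protected allylic alcohol 22. An ester at C12 would not survive the hydride reductions, the carbanion or the borohydride used to build the ring, so C12 travels as a silyl ether. It is raised to the ester only once the ring is closed.

**C2–C3 (22 to 21 to 19).** The ten-membered ring is opened at C2–C3, the only ring bond whose two carbons are both allylic. One end can then be a sulfone-stabilised allylic carbanion and the other an allylic bromide (19). Both trisubstituted alkenes sit in the open chain, where their geometry can be fixed before closure. The sulfone is placed on C2, not C3: its removal passes through an allyl unit, and only C2–C1–C10 has one less substituted and one fully substituted terminus.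

**C4=C5 (19 to 17, 16, then 14 and 15; 14 to 13).** The C3 bromide goes back through alcohol 17 and enoate 16 to aldehyde 14 and the stabilised ylide 15. This olefination reliably gives the E-trisubstituted alkene. Aldehyde 14 is unmasked from acetal 13.

**C1=C10 and the sulfone (13 to 11, 10, then 8 and 9).** The C2 sulfone comes from allylic alcohol 11, and this from enoate 10, made from methyl ketone 8 and phosphonate 9. The ketone must be olefinated before the aldehyde is released, because the sulfone has to end on C2. This is why the aldehyde is carried as an acetal.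

**Ring alkene of the terpene (8 to 5).** Keto acetal 8 is the product of cleaving the trisubstituted ring alkene of 5, with the two new carbonyl carbons differentiated in the same operation. The former ring stereocentre becomes C7, flanked by C6 and C8.

**C12–O (5 to 4 to 1).** The silyloxy group is traced to alcohol 4, and this to (R)-limonene 1 by allylic metalation at the isopropenyl methyl. The absolute configuration of the whole synthesis comes from 1.

## Alternatives that were turned down

**Alternative 1:** Ring B is cut at C6–C7. In the forward step the extended silyl dienol ether A1 is oxidised at an anode. A1 is a ring A cyclohexadiene with an exocyclic C5=C6 methylene, the C10 quaternary centre and an allylsilane side chain. The radical cation is trapped at C6 by the γ-carbon (C7) of the allylsilane, and loss of both silyl groups gives (+)-α-cyperone A2.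
- For it: the C3 carbonyl and the C4=C5 alkene are present by construction. On this point it is stronger than the chosen route, which has to place the alkene by equilibration and then oxidise C3–H selectively.
- Against it: C10 must be made beforehand as a quaternary stereocentre of defined absolute configuration. C7 is then set relative to it across the forming ring. The terminator gives an isopropenyl group, so C12 of A2 must still be oxidised to the ester, in the presence of the enone's own allylic positions, before the material could join the route at 30.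
- In comparison: the chosen strategy takes its absolute configuration from 1, lets C7 control C10, and fixes the C12 oxygen in the first step.

**Alternative 2:** Both rings are cut at once, at C5–C10 and C3–C4. In the forward step a zerovalent nickel catalyst with a triaryl phosphite ligand effects an intramolecular [4+2] cycloaddition of dienyne A3. A3 is a chain derived from 1 carrying a methyl-capped alkyne and an E,E silyl dienol ether. The product is the 3α-silyloxy triene A4.
- For it: two rings, two C–C bonds, the C3 oxygen and the C4=C5 alkene are made in one step from the same chiral pool. In bond-forming economy it is stronger than the chosen route.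
- Against it: the diene terminus that becomes C10 is fully substituted, which is demanding for a metal-catalysed cycloaddition. A4 carries the C3 oxygen on the α face, so C3 must be inverted. The extra C1=C2 alkene must be reduced in the presence of C4=C5 and the side-chain alkene. C12 is still a methyl group.
- In comparison: several corrective steps would follow the key step. The chosen route is longer before its key step, but it gives a product (29) with nothing to undo and needs only the oxygenation of C3 and C5.

**Alternative 3:** Ring B is cut at C7–C8. In the forward step single-electron reduction of the N-(acyloxy)phthalimide A5 releases a primary C8 radical. It adds 6-exo to C7 of the side chain and expels a sulfonyl radical, giving keto ester A6, which is identical with 30.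
- For it: A6 has the enone and the acrylate in place, so it bypasses both the alkene-placement problem of step 17 and the C–H oxidation of step 18. The conditions are mild, and an equatorial C7 substituent is the expected outcome. Judged from the key step onward it is the strongest of the three and probably shorter overall than the chosen route.
- Against it: A5 needs an enantioselective construction of the C10 quaternary centre, and a densely functionalised side chain must be assembled on C5. C7 is created in the radical step, with nothing but the ring conformation to control it.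
- In comparison: the chosen strategy needs no asymmetric step, since every stereocentre derives from C7 of 1. Its key step uses one catalytic acid and has close precedent in the germacrene A acid series.

Key step: step 17

Remark on the chemistry: germacrane/eudesmane atom numbers (C1–C15) are used for all intermediates, open-chain ones included; TBDPS is tert-butyldiphenylsilyl. Configurations at C2 of 21 and at the peroxy-ketal carbon of 6 and 7 are left undefined because those centres are later destroyed. Trienes 21–26 are kept at or below 25 °C and purified on Et3N-deactivated silica.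

## Steps

Step 1
Reactants: 1 (R)-limonene
Product: 4 (R)-2-(4-methylcyclohex-3-en-1-yl)prop-2-en-1-ol, via allyllithium 2 (not isolated), via allylboronate 3 (not isolated)
Conditions: n-BuLi, TMEDA, 25 °C; B(OMe)3, THF, −78 °C; H2O2, aq NaOH, 0 °C
Reagents that add atoms: hydrogen peroxide, OO
Why: Allylic metalation with n-BuLi·TMEDA takes the proton from the isopropenyl methyl of limonene, not from C4–H or the ring, so the stereocentre is untouched; the allyllithium has two equivalent CH2 termini, so borylation and oxidation of the C–B bond can only give the primary allylic alcohol.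

Step 2
Reactants: 4 (R)-2-(4-methylcyclohex-3-en-1-yl)prop-2-en-1-ol
Product: 5 TBDPS ether of 4
Conditions: TBDPSCl, imidazole, DMF, 25 °C
Reagents that add atoms: tert-butyl(chloro)diphenylsilane, CC(C)(C)[Si](Cl)(c1ccccc1)c1ccccc1
Why: Standard silylation of a primary alcohol; the TBDPS ether is chosen because it must outlast acid (steps 3 and 7), i-Bu2AlH, amide base and LiBHEt3 and is removed by fluoride alone.

Step 3
Reactants: 5 TBDPS ether of 4
Product: 8 (5R)-5-[3-(TBDPS-oxy)prop-1-en-2-yl]-7,7-dimethoxyheptan-2-one, via hydroperoxy ketal aldehyde 6 (not isolated), via hydroperoxy ketal acetal 7 (not isolated)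
Conditions: O3, CH2Cl2/MeOH, −78 °C (Sudan Red 7B end point); TsOH·H2O, −78 → 25 °C; NaHCO3, Me2S
Reagents that add atoms: ozone, [O-][O+]=O; methanol, CO
Why: Ozonolysis with Schreiber's unsymmetrical work-up: the electron-rich trisubstituted ring alkene is ozonised ahead of the 1,1-disubstituted alkene, which is deactivated by its allylic silyloxy group; the carbonyl oxide forms on the methyl-bearing carbon and is trapped by methanol, so TsOH acetalises only the free aldehyde (future C5) and Me2S then releases the methyl ketone (future C10).

Step 4
Reactants: 8 (5R)-5-[3-(TBDPS-oxy)prop-1-en-2-yl]-7,7-dimethoxyheptan-2-one; 9 triethyl phosphonoacetate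
Product: 10 ethyl (2E,6R)-6-[3-(TBDPS-oxy)prop-1-en-2-yl]-8,8-dimethoxy-3-methyloct-2-enoate
Conditions: NaH, THF, 0 → 45 °C; chromatographic removal of the Z isomer
Reagents that add atoms: none
Why: Horner–Wadsworth–Emmons olefination of the methyl ketone builds C1=C10; the E isomer (ester trans to the longer chain) is favoured, but a methyl ketone gives only moderate selectivity, so the minor Z isomer is removed by chromatography at this early, cheap stage.

Step 5
Reactants: 10 ethyl (2E,6R)-6-[3-(TBDPS-oxy)prop-1-en-2-yl]-8,8-dimethoxy-3-methyloct-2-enoate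
Product: 11 (2E,6R)-6-[3-(TBDPS-oxy)prop-1-en-2-yl]-8,8-dimethoxy-3-methyloct-2-en-1-ol
Conditions: i-Bu2AlH, CH2Cl2, −78 °C
Reagents that add atoms: none
Why: 1,2-Reduction of the enoate by i-Bu2AlH at low temperature gives the allylic alcohol; acetal, silyl ether and alkene geometry are unaffected.

Step 6
Reactants: 11 (2E,6R)-6-[3-(TBDPS-oxy)prop-1-en-2-yl]-8,8-dimethoxy-3-methyloct-2-en-1-ol
Product: 13 [(2E,6R)-6-[3-(TBDPS-oxy)prop-1-en-2-yl]-8,8-dimethoxy-3-methyloct-2-en-1-yl] phenyl sulfone, via allylic mesylate 12 (not isolated)
Conditions: MsCl, Et3N, THF, −20 °C; then PhSO2Na, n-Bu4NI (cat.), DMF, 25 °C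
Reagents that add atoms: sodium benzenesulfinate, [Na+].[O-]S(=O)c1ccccc1
Why: The allylic mesylate is displaced at the primary carbon by the sulfur of benzenesulfinate (SN2), keeping the E alkene; the sulfone is put on C2 so that its later removal passes through an allyl unit whose two termini differ in substitution.

Step 7
Reactants: 13 [(2E,6R)-6-[3-(TBDPS-oxy)prop-1-en-2-yl]-8,8-dimethoxy-3-methyloct-2-en-1-yl] phenyl sulfone
Product: 14 (3R,6E)-3-[3-(TBDPS-oxy)prop-1-en-2-yl]-6-methyl-8-(phenylsulfonyl)oct-6-enal
Conditions: pyridinium tosylate, acetone/H2O, 45 °C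
Reagents that add atoms: water, O
Why: Acid-catalysed acetal hydrolysis unmasks the C5 aldehyde; silyl ether and sulfone tolerate the mild acid, and the stereocentre is β to the carbonyl, so it cannot epimerise.

Step 8
Reactants: 14 (3R,6E)-3-[3-(TBDPS-oxy)prop-1-en-2-yl]-6-methyl-8-(phenylsulfonyl)oct-6-enal; 15 ethyl 2-(triphenylphosphoranylidene)propanoate
Product: 16 ethyl (2E,5R,8E)-5-[3-(TBDPS-oxy)prop-1-en-2-yl]-2,8-dimethyl-10-(phenylsulfonyl)deca-2,8-dienoate
Conditions: CH2Cl2, 25 °C
Reagents that add atoms: none
Why: Wittig reaction of a stabilised, α-methyl-substituted ylide with an aldehyde gives the E-trisubstituted enoate (C4=C5) with high selectivity; the ylide is too weak a base to deprotonate the sulfone.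

Step 9
Reactants: 16 ethyl (2E,5R,8E)-5-[3-(TBDPS-oxy)prop-1-en-2-yl]-2,8-dimethyl-10-(phenylsulfonyl)deca-2,8-dienoate
Product: 17 (2E,5R,8E)-5-[3-(TBDPS-oxy)prop-1-en-2-yl]-2,8-dimethyl-10-(phenylsulfonyl)deca-2,8-dien-1-ol
Conditions: i-Bu2AlH, CH2Cl2, −78 °C
Reagents that add atoms: none
Why: i-Bu2AlH reduces the enoate to the allylic alcohol; the sulfone is inert at −78 °C.

Step 10
Reactants: 17 (2E,5R,8E)-5-[3-(TBDPS-oxy)prop-1-en-2-yl]-2,8-dimethyl-10-(phenylsulfonyl)deca-2,8-dien-1-ol
Product: 19 [(2E,6R,8E)-10-bromo-6-[3-(TBDPS-oxy)prop-1-en-2-yl]-3,9-dimethyldeca-2,8-dien-1-yl] phenyl sulfone, via allylic mesylate 18 (not isolated)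
Conditions: MsCl, Et3N, THF, −40 °C; then LiBr, THF, 0 °C
Reagents that add atoms: lithium bromide, [Li+].[Br-]
Why: Mesylation and SN2 displacement by bromide at the primary allylic carbon give the bromide without allylic transposition; it is used at once.

Step 11
Reactants: 19 [(2E,6R,8E)-10-bromo-6-[3-(TBDPS-oxy)prop-1-en-2-yl]-3,9-dimethyldeca-2,8-dien-1-yl] phenyl sulfone
Product: 21 (7R)-12-(TBDPS-oxy)-2-(phenylsulfonyl)germacra-1(10)E,4E,11(13)-triene, via lithiated sulfone 20 (not isolated)
Conditions: LiN(SiMe3)2, THF, 0 °C, slow addition of 19 (final ca. 2 mM)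
Reagents that add atoms: none
Why: Intramolecular alkylation of the sulfone-stabilised allylic carbanion by the allylic bromide (Biellmann/Julia-type allyl–allyl coupling) under high dilution forms C2–C3 and the ten-membered ring; alkylation occurs α to sulfur, both trisubstituted alkenes are already E, and the new C2 centre is irrelevant because the sulfone is removed next.

Step 12
Reactants: 21 (7R)-12-(TBDPS-oxy)-2-(phenylsulfonyl)germacra-1(10)E,4E,11(13)-triene
Product: 22 (7R)-12-(TBDPS-oxy)germacra-1(10)E,4E,11(13)-triene
Conditions: PdCl2(dppp) (5 mol %), LiBHEt3, THF, 0 °C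
Reagents that add atoms: none
Why: Reductive desulfonylation of an allylic sulfone: zerovalent palladium formed in situ ionises the C2–S bond to a π-allyl complex and hydride is delivered to the less substituted C2 terminus, so C1=C10 stays in place and E; the fully substituted C10 terminus does not form the σ-complex needed to scramble geometry.

Step 13
Reactants: 22 (7R)-12-(TBDPS-oxy)germacra-1(10)E,4E,11(13)-triene
Product: 23 (7R)-germacra-1(10)E,4E,11(13)-trien-12-ol
Conditions: n-Bu4NF, THF, 0 → 25 °C
Reagents that add atoms: none
Why: Fluoride cleaves the silyl ether under non-acidic conditions that the acid-labile triene tolerates; the temperature is kept low to avoid Cope rearrangement.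

Step 14
Reactants: 23 (7R)-germacra-1(10)E,4E,11(13)-trien-12-ol
Product: 24 (7R)-germacra-1(10)E,4E,11(13)-trien-12-al
Conditions: MnO2, CH2Cl2, 25 °C
Reagents that add atoms: none
Why: MnO2 oxidises the allylic alcohol selectively to the α-methylene aldehyde under neutral conditions; the ring alkenes are not affected.

Step 15
Reactants: 24 (7R)-germacra-1(10)E,4E,11(13)-trien-12-al
Product: 25 (7R)-germacra-1(10)E,4E,11(13)-trien-12-oic acid
Conditions: NaClO2, NaH2PO4, 2-methylbut-2-ene, t-BuOH/H2O, 0 °C
Reagents that add atoms: sodium chlorite, [Na+].[O-]Cl=O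
Why: Pinnick oxidation converts the enal into the acrylic acid; the large excess of 2-methylbut-2-ene removes HOCl before it can reach the ring alkenes, and any acid-induced ring closure at this point would only anticipate step 17.

Step 16
Reactants: 25 (7R)-germacra-1(10)E,4E,11(13)-trien-12-oic acid
Product: 26 methyl (7R)-germacra-1(10)E,4E,11(13)-trien-12-oate
Conditions: TMSCHN2, toluene/MeOH, 0 °C
Reagents that add atoms: (trimethylsilyl)diazomethane, C[Si](C)(C)C=[N+]=[N-]
Why: Methylation with TMSCHN2 in methanol is neutral and fast at 0 °C, so the triene is neither heated nor exposed to acid or base.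

Step 17
Reactants: 26 methyl (7R)-germacra-1(10)E,4E,11(13)-trien-12-oate
Product: 29 methyl eudesma-4,11(13)-dien-12-oate, via methyl β-costate 27 (not isolated), via methyl α-costate 28 (not isolated)
Conditions: TsOH·H2O (10 mol %), CH2Cl2, 0 → 25 °C; then 40 °C until the alkene isomers have converged
Reagents that add atoms: none
Why: TsOH protonates C1 of the C1=C10 alkene to give the tertiary C10 cation, which the C4=C5 alkene, held across the ring by the E,E-1,5-diene, captures through C5; the resulting tertiary C4 cation then loses a proton. The closest known reaction is the acid-induced transannular cyclisation of (E,E)-germacra-1(10),4-dienes to selinene-type eudesmanes, documented for germacrene A and for its C12 acid, which gives the costic acids. Ring A closes in a 6-endo mode (both alkene carbons C4 and C5 end inside it) and ring B in a 6-exo mode (only C5 lies in it). The one new stereocentre, C10, is set by the reacting conformer: the pseudo-equatorial C7 acrylate selects the crossed conformer in which C14 and C15 both point to the β face, so the bond forms with C14 β. Chemoselectivity follows from the electronics of the three alkenes: the acrylate is too electron-poor to be protonated, and protonation at C5 gives a C4 cation with no productive six-membered closure, which simply reverts. The step needs loss of H5 and not of H3 or H15: under kinetic control 27 and 28 form beside 29, but the same acid re-protonates their less substituted alkenes and drains them to the tetrasubstituted, most stable alkene. Because the germacrene is consumed at 0–25 °C, the later equilibration can be warmed without risk of Cope rearrangement.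

Step 18
Reactants: 29 methyl eudesma-4,11(13)-dien-12-oate
Product: 30 methyl 3-oxoeudesma-4,11(13)-dien-12-oate
Conditions: CrO3, 3,5-dimethylpyrazole, CH2Cl2, −20 °C
Reagents that add atoms: chromium trioxide, O=[Cr](=O)=O
Why: Allylic oxidation with hexavalent chromium (Salmond conditions) turns an allylic methylene of a fully substituted cycloalkene into the enone; C3 should be preferred over C6 because its pseudoaxial hydrogen is aligned and unhindered, whereas the aligned (axial, β) hydrogen on C6 is shielded by the C14 methyl and flanked by C7, and the electron-poor acrylate is not attacked.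

Step 19
Reactants: 30 methyl 3-oxoeudesma-4,11(13)-dien-12-oate
Product: 31 methyl 3β-hydroxyeudesma-4,11(13)-dien-12-oate
Conditions: NaBH4, CeCl3·7H2O, MeOH, −78 → −40 °C
Reagents that add atoms: none
Why: Luche reduction gives 1,2-reduction only; hydride enters axially from the α face, away from the β C14 methyl, to give the equatorial 3β-alcohol, and the CeCl3/methanol system at low temperature suppresses conjugate reduction of the acrylate.

Step 20
Reactants: 31 methyl 3β-hydroxyeudesma-4,11(13)-dien-12-oate; 32 angelic acid
Product: 34 methyl 3β-(angeloyloxy)eudesma-4,11(13)-dien-12-oate, via mixed anhydride 33 (not isolated)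
Conditions: 32, 2,4,6-Cl3C6H2COCl, Et3N, toluene, 25 °C; then 31, toluene, 75 °C
Reagents that add atoms: none
Why: Yamaguchi esterification through the mixed 2,4,6-trichlorobenzoic anhydride acylates the alcohol with retention at C3 and without a nucleophilic catalyst, the established way to keep an angelate from isomerising to the tiglate.

Step 21
Reactants: 34 methyl 3β-(angeloyloxy)eudesma-4,11(13)-dien-12-oate
Product: 35 methyl 3β-(angeloyloxy)-5α-hydroperoxyeudesma-4(15),11(13)-dien-12-oate
Conditions: O2, hν (>500 nm), tetraphenylporphyrin (cat.), CH2Cl2, −20 °C; no reductive work-up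
Reagents that add atoms: dioxygen, O=O
Why: Schenck ene reaction: singlet oxygen attacks only the electron-rich tetrasubstituted C4=C5 alkene (acrylate and angelate are electron-poor), from the α face opposite the axial C14 methyl and the 3β-ester; the perepoxide leans to the C15/C6 side (cis effect), where the C15 methyl offers an aligned hydrogen while H6α is equatorial, so oxygen ends on C5 and the alkene moves to C4=C15; the low-energy sensitiser cannot isomerise the angelate.

## Compound list

1 | (R)-limonene | CC1=CC[C@@H](CC1)C(C)=C | starting material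
2 | 2-[(1R)-4-methylcyclohex-3-en-1-yl]allyllithium | [Li]CC(=C)[C@@H]1CCC(C)=CC1 | intermediate
3 | dimethyl {2-[(1R)-4-methylcyclohex-3-en-1-yl]allyl}boronate | COB(OC)CC(=C)[C@@H]1CCC(C)=CC1 | intermediate
4 | (R)-2-(4-methylcyclohex-3-en-1-yl)prop-2-en-1-ol | C=C(CO)[C@@H]1CCC(C)=CC1 | intermediate
5 | tert-butyl{[2-((1R)-4-methylcyclohex-3-en-1-yl)allyl]oxy}diphenylsilane (TBDPS ether of 4) | C=C(CO[Si](c1ccccc1)(c1ccccc1)C(C)(C)C)[C@@H]1CCC(C)=CC1 | intermediate
6 | (3R)-3-[3-(TBDPS-oxy)prop-1-en-2-yl]-6-hydroperoxy-6-methoxyheptanal (C6 epimers) | C=C(CO[Si](c1ccccc1)(c1ccccc1)C(C)(C)C)[C@@H](CC=O)CCC(C)(OC)OO | intermediate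
7 | (5R)-5-[3-(TBDPS-oxy)prop-1-en-2-yl]-2-hydroperoxy-2,7,7-trimethoxyheptane (C2 epimers) | C=C(CO[Si](c1ccccc1)(c1ccccc1)C(C)(C)C)[C@@H](CC(OC)OC)CCC(C)(OC)OO | intermediate
8 | (5R)-5-[3-(TBDPS-oxy)prop-1-en-2-yl]-7,7-dimethoxyheptan-2-one | C=C(CO[Si](c1ccccc1)(c1ccccc1)C(C)(C)C)[C@@H](CC(OC)OC)CCC(C)=O | intermediate
9 | triethyl phosphonoacetate | CCOC(=O)CP(=O)(OCC)OCC | starting material
10 | ethyl (2E,6R)-6-[3-(TBDPS-oxy)prop-1-en-2-yl]-8,8-dimethoxy-3-methyloct-2-enoate | C=C(CO[Si](c1ccccc1)(c1ccccc1)C(C)(C)C)[C@@H](CC(OC)OC)CC/C(C)=C/C(=O)OCC | intermediate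
11 | (2E,6R)-6-[3-(TBDPS-oxy)prop-1-en-2-yl]-8,8-dimethoxy-3-methyloct-2-en-1-ol | C=C(CO[Si](c1ccccc1)(c1ccccc1)C(C)(C)C)[C@@H](CC(OC)OC)CC/C(C)=C/CO | intermediate
12 | methanesulfonate of 11 | C=C(CO[Si](c1ccccc1)(c1ccccc1)C(C)(C)C)[C@@H](CC(OC)OC)CC/C(C)=C/COS(C)(=O)=O | intermediate
13 | [(2E,6R)-6-[3-(TBDPS-oxy)prop-1-en-2-yl]-8,8-dimethoxy-3-methyloct-2-en-1-yl] phenyl sulfone | C=C(CO[Si](c1ccccc1)(c1ccccc1)C(C)(C)C)[C@@H](CC(OC)OC)CC/C(C)=C/CS(=O)(=O)c1ccccc1 | intermediate
14 | (3R,6E)-3-[3-(TBDPS-oxy)prop-1-en-2-yl]-6-methyl-8-(phenylsulfonyl)oct-6-enal | C=C(CO[Si](c1ccccc1)(c1ccccc1)C(C)(C)C)[C@@H](CC=O)CC/C(C)=C/CS(=O)(=O)c1ccccc1 | intermediate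
15 | ethyl 2-(triphenylphosphoranylidene)propanoate | CCOC(=O)C(C)=P(c1ccccc1)(c1ccccc1)c1ccccc1 | starting material
16 | ethyl (2E,5R,8E)-5-[3-(TBDPS-oxy)prop-1-en-2-yl]-2,8-dimethyl-10-(phenylsulfonyl)deca-2,8-dienoate | C=C(CO[Si](c1ccccc1)(c1ccccc1)C(C)(C)C)[C@@H](C/C=C(\C)C(=O)OCC)CC/C(C)=C/CS(=O)(=O)c1ccccc1 | intermediate
17 | (2E,5R,8E)-5-[3-(TBDPS-oxy)prop-1-en-2-yl]-2,8-dimethyl-10-(phenylsulfonyl)deca-2,8-dien-1-ol | C=C(CO[Si](c1ccccc1)(c1ccccc1)C(C)(C)C)[C@@H](C/C=C(\C)CO)CC/C(C)=C/CS(=O)(=O)c1ccccc1 | intermediate
18 | methanesulfonate of 17 | C=C(CO[Si](c1ccccc1)(c1ccccc1)C(C)(C)C)[C@@H](C/C=C(\C)COS(C)(=O)=O)CC/C(C)=C/CS(=O)(=O)c1ccccc1 | intermediate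
19 | [(2E,6R,8E)-10-bromo-6-[3-(TBDPS-oxy)prop-1-en-2-yl]-3,9-dimethyldeca-2,8-dien-1-yl] phenyl sulfone | C=C(CO[Si](c1ccccc1)(c1ccccc1)C(C)(C)C)[C@@H](C/C=C(\C)CBr)CC/C(C)=C/CS(=O)(=O)c1ccccc1 | intermediate
20 | α-lithio derivative of 19 (lithium on C2) | C=C(CO[Si](c1ccccc1)(c1ccccc1)C(C)(C)C)[C@@H](C/C=C(\C)CBr)CC/C(C)=C/C([Li])S(=O)(=O)c1ccccc1 | intermediate
21 | (7R)-12-(TBDPS-oxy)-2-(phenylsulfonyl)germacra-1(10)E,4E,11(13)-triene (C2 epimers) | C=C(CO[Si](c1ccccc1)(c1ccccc1)C(C)(C)C)[C@@H]1CC/C(C)=C/C(S(=O)(=O)c2ccccc2)C/C(C)=C/C1 | intermediate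
22 | (7R)-12-(TBDPS-oxy)germacra-1(10)E,4E,11(13)-triene | C=C(CO[Si](c1ccccc1)(c1ccccc1)C(C)(C)C)[C@@H]1CC/C(C)=C/CC/C(C)=C/C1 | intermediate
23 | (7R)-germacra-1(10)E,4E,11(13)-trien-12-ol | C=C(CO)[C@@H]1CC/C(C)=C/CC/C(C)=C/C1 | intermediate
24 | (7R)-germacra-1(10)E,4E,11(13)-trien-12-al | C=C(C=O)[C@@H]1CC/C(C)=C/CC/C(C)=C/C1 | intermediate
25 | (7R)-germacra-1(10)E,4E,11(13)-trien-12-oic acid | C=C(C(=O)O)[C@@H]1CC/C(C)=C/CC/C(C)=C/C1 | intermediate
26 | methyl (7R)-germacra-1(10)E,4E,11(13)-trien-12-oate | C=C(C(=O)OC)[C@@H]1CC/C(C)=C/CC/C(C)=C/C1 | intermediate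
27 | methyl eudesma-4(15),11(13)-dien-12-oate (methyl β-costate; 5α-H, 7β side chain, 10β-methyl) | C=C(C(=O)OC)[C@@H]1CC[C@@]2(C)CCCC(=C)[C@@H]2C1 | intermediate
28 | methyl eudesma-3,11(13)-dien-12-oate (methyl α-costate; 5α-H) | C=C(C(=O)OC)[C@@H]1CC[C@@]2(C)CCC=C(C)[C@@H]2C1 | intermediate
29 | methyl eudesma-4,11(13)-dien-12-oate (7β side chain, 10β-methyl) | C=C(C(=O)OC)[C@@H]1CC[C@@]2(C)CCCC(C)=C2C1 | intermediate
30 | methyl 3-oxoeudesma-4,11(13)-dien-12-oate | C=C(C(=O)OC)[C@@H]1CC[C@@]2(C)CCC(=O)C(C)=C2C1 | intermediate
31 | methyl 3β-hydroxyeudesma-4,11(13)-dien-12-oate | C=C(C(=O)OC)[C@@H]1CC[C@@]2(C)CC[C@H](O)C(C)=C2C1 | intermediate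
32 | angelic acid | C/C=C(/C)C(=O)O | starting material
33 | angelic 2,4,6-trichlorobenzoic anhydride | C/C=C(/C)C(=O)OC(=O)c1c(Cl)cc(Cl)cc1Cl | intermediate
34 | methyl 3β-(angeloyloxy)eudesma-4,11(13)-dien-12-oate | C=C(C(=O)OC)[C@@H]1CC[C@@]2(C)CC[C@H](OC(=O)/C(C)=C\C)C(C)=C2C1 | intermediate
35 | methyl 3β-(angeloyloxy)-5α-hydroperoxyeudesma-4(15),11(13)-dien-12-oate | C=C(C(=O)OC)[C@@H]1CC[C@@]2(C)CC[C@H](OC(=O)/C(C)=C\C)C(=C)[C@]2(OO)C1 | target

## Step count and least certain steps

Total step count: 21. Longest linear sequence: 21 steps (1 to 35); 9, 15 and 32 enter as purchased reagents.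

**Step 17 (key step).** The most likely failure is in the fate of the C4 cation. Proton loss is spread over H3, H15 and H5, and the equilibration that should drain 27 and 28 into 29 may stall at ambient temperature. Heating is not possible while any germacrene remains, because of the Cope rearrangement. The trisubstituted isomer 28 in particular may persist. The fallback separates ring closure from alkene placement. It sets out from 26. The ring is closed in aqueous acetone with dilute H2SO4 at 0 °C, so that water intercepts the C4 cation from the less hindered α face. This should give methyl 4α-hydroxyeudesm-11(13)-en-12-oate F1, a stable tertiary alcohol that cannot undergo Cope rearrangement and can be purified. F1 is then dehydrated under forcing, fully equilibrating conditions (TsOH, benzene, reflux) and comes back to the route at 29. The C4 configuration of F1 is immaterial.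

**Step 3.** Ozone may also cleave the 1,1-disubstituted side-chain alkene if the end point is overrun, because the rate difference between the two alkenes is finite. The fallback replaces the oxidant by one with a much larger preference for the trisubstituted alkene. It sets out from 5. Epoxidation with mCPBA (CH2Cl2, NaHCO3, 0 °C) should give the ring epoxide F2 as a mixture of diastereomers. Cleavage with HIO4 in aqueous THF gives keto aldehyde F3. Aldehyde-selective acetalisation (HC(OMe)3, MeOH, CeCl3·7H2O) returns to the route at 8.

**Step 11.** Bimolecular alkylation (oligomers) and elimination of HBr may outrun ring closure, because a ten-membered ring is formed against transannular strain and the entropic cost is high. The fallback closes the same C2–C3 bond by reductive allyl–allyl coupling at a metal, not by a carbanion. It sets out from 11 and proceeds as follows.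
- Acetal hydrolysis (pyridinium tosylate, wet acetone) gives hydroxy aldehyde F4.
- Wittig reaction with 15 gives hydroxy enoate F5.
- i-Bu2AlH gives diol F6.
- MsCl/Et3N followed by LiBr gives the bis(allylic bromide) F7.
- Slow addition of F7 to Ni(cod)2 (zerovalent nickel) in DMF couples the two allyl termini and returns to the route at 22.

This also makes step 12 unnecessary. The price is the known tendency of allylnickel intermediates to erode alkene geometry.

**Step 12.** Hydride may be delivered to the C10 terminus of the allyl intermediate, or the allyl–palladium unit may equilibrate, so that the alkene is transposed or its geometry is lost. The fallback changes the mechanism to electron transfer and the order of events. It sets out from 21. The silyl ether is removed first (n-Bu4NF, THF) to give sulfonyl alcohol F8. As its lithium alkoxide the allylic C–O bond is protected, and the sulfone is cleaved with lithium in ethylamine at −78 °C, as is usual for polyprenyl sulfones. The route is rejoined at 23.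

**Step 21.** The allylic ester slows the ene reaction of the C4=C5 alkene. Slower channels may then take a larger share: hydrogen abstraction from C6 or C3, attack on the β face, photo-oxidation of the angelate, and radical rearrangement of the product peroxide. The fallback carries out the oxygenation on a more electron-rich substrate and brings the angelate in afterwards. It sets out from 31 and proceeds as follows.
- Silylation (TBSCl, imidazole) gives silyl ether F9.
- Photo-oxygenation under the conditions of step 21 gives hydroperoxide F10.
- The hydroperoxide is masked with 2-methoxypropene and pyridinium tosylate as the peroxyketal F11.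
- Fluoride frees the C3 alcohol F12.
- Yamaguchi esterification with 32, kept at or below 60 °C, gives angelate F13.
- Aqueous acetic acid in THF removes the peroxyketal and returns to the route at 35.

## Further compounds

F1 | step 17 | methyl 4α-hydroxyeudesm-11(13)-en-12-oate | C=C(C(=O)OC)[C@@H]1CC[C@@]2(C)CCC[C@@](C)(O)[C@@H]2C1
F2 | step 3 | 1,2-epoxide of 5 (ring epoxide, mixture of diastereomers) | C=C(CO[Si](c1ccccc1)(c1ccccc1)C(C)(C)C)[C@@H]1CCC2(C)OC2C1
F3 | step 3 | (3R)-3-[3-(TBDPS-oxy)prop-1-en-2-yl]-6-oxoheptanal | C=C(CO[Si](c1ccccc1)(c1ccccc1)C(C)(C)C)[C@@H](CC=O)CCC(C)=O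
F4 | step 11 | (3R,6E)-3-[3-(TBDPS-oxy)prop-1-en-2-yl]-8-hydroxy-6-methyloct-6-enal | C=C(CO[Si](c1ccccc1)(c1ccccc1)C(C)(C)C)[C@@H](CC=O)CC/C(C)=C/CO
F5 | step 11 | ethyl (2E,5R,8E)-5-[3-(TBDPS-oxy)prop-1-en-2-yl]-10-hydroxy-2,8-dimethyldeca-2,8-dienoate | C=C(CO[Si](c1ccccc1)(c1ccccc1)C(C)(C)C)[C@@H](C/C=C(\C)C(=O)OCC)CC/C(C)=C/CO
F6 | step 11 | (2E,5R,8E)-5-[3-(TBDPS-oxy)prop-1-en-2-yl]-2,8-dimethyldeca-2,8-diene-1,10-diol | C=C(CO[Si](c1ccccc1)(c1ccccc1)C(C)(C)C)[C@@H](C/C=C(\C)CO)CC/C(C)=C/CO
F7 | step 11 | (2E,5R,8E)-1,10-dibromo-5-[3-(TBDPS-oxy)prop-1-en-2-yl]-2,8-dimethyldeca-2,8-diene | C=C(CO[Si](c1ccccc1)(c1ccccc1)C(C)(C)C)[C@@H](C/C=C(\C)CBr)CC/C(C)=C/CBr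
F8 | step 12 | (7R)-2-(phenylsulfonyl)germacra-1(10)E,4E,11(13)-trien-12-ol (C2 epimers) | C=C(CO)[C@@H]1CC/C(C)=C/C(S(=O)(=O)c2ccccc2)C/C(C)=C/C1
F9 | step 21 | methyl 3β-[(tert-butyldimethylsilyl)oxy]eudesma-4,11(13)-dien-12-oate | C=C(C(=O)OC)[C@@H]1CC[C@@]2(C)CC[C@H](O[Si](C)(C)C(C)(C)C)C(C)=C2C1
F10 | step 21 | methyl 3β-[(tert-butyldimethylsilyl)oxy]-5α-hydroperoxyeudesma-4(15),11(13)-dien-12-oate | C=C(C(=O)OC)[C@@H]1CC[C@@]2(C)CC[C@H](O[Si](C)(C)C(C)(C)C)C(=C)[C@]2(OO)C1
F11 | step 21 | methyl 3β-[(tert-butyldimethylsilyl)oxy]-5α-[(2-methoxypropan-2-yl)peroxy]eudesma-4(15),11(13)-dien-12-oate | C=C(C(=O)OC)[C@@H]1CC[C@@]2(C)CC[C@H](O[Si](C)(C)C(C)(C)C)C(=C)[C@]2(OOC(C)(C)OC)C1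
F12 | step 21 | methyl 3β-hydroxy-5α-[(2-methoxypropan-2-yl)peroxy]eudesma-4(15),11(13)-dien-12-oate | C=C(C(=O)OC)[C@@H]1CC[C@@]2(C)CC[C@H](O)C(=C)[C@]2(OOC(C)(C)OC)C1
F13 | step 21 | methyl 3β-(angeloyloxy)-5α-[(2-methoxypropan-2-yl)peroxy]eudesma-4(15),11(13)-dien-12-oate | C=C(C(=O)OC)[C@@H]1CC[C@@]2(C)CC[C@H](OC(=O)/C(C)=C\C)C(=C)[C@]2(OOC(C)(C)OC)C1
A1 | alternative 1 | tert-butyldimethylsilyl dienol ether of the ring A enone, with C5=C6 methylene, C10 methyl and (E)-4-methyl-5-(trimethylsilyl)pent-3-enyl chain | C=C1C(C)=C(O[Si](C)(C)C(C)(C)C)CC[C@]1(C)CC/C=C(\C)C[Si](C)(C)C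
A2 | alternative 1 | (+)-α-cyperone | C=C(C)[C@@H]1CC[C@@]2(C)CCC(=O)C(C)=C2C1
A3 | alternative 2 | tert-butyl{[(1E,3E,7R)-7-(but-2-yn-1-yl)-4,8-dimethylnona-1,3,8-trien-1-yl]oxy}dimethylsilane | C=C(C)[C@@H](CC#CC)CC/C(C)=C/C=C/O[Si](C)(C)C(C)(C)C
A4 | alternative 2 | 3α-[(tert-butyldimethylsilyl)oxy]eudesma-1,4,11-triene | C=C(C)[C@@H]1CC[C@@]2(C)C=C[C@@H](O[Si](C)(C)C(C)(C)C)C(C)=C2C1
A5 | alternative 3 | N-(acyloxy)phthalimide of the ring A enone acid, with C10 propanoate chain and C5 (Z)-3-(methoxycarbonyl)-4-(phenylsulfonyl)but-2-enyl chain | CC1=C(C/C=C(\CS(=O)(=O)c2ccccc2)C(=O)OC)[C@@](C)(CCC(=O)ON2C(=O)c3ccccc3C2=O)CCC1=O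
A6 | alternative 3 | methyl 3-oxoeudesma-4,11(13)-dien-12-oate | C=C(C(=O)OC)[C@@H]1CC[C@@]2(C)CCC(=O)C(C)=C2C1
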